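(All runs stem from a simulated flask with constants of no real substance; the scatter is artificial.)

In ochre, a small charge of Z stops D early: Z is the limiting reagent at half the E, and D stands level. For north, I follow what happens to E while it waits for Z.

| flask | E | Z | remark | time |
|---|---|---|---|---|
| violet | 20 mM | 20 mM | run made earlier |  |
| ochre | 20 mM | 10 mM | run made earlier |  |
| blue | 20 mM | 40 mM | run made earlier |  |
| south-east | 20 mM | 20.0 mM (fed, over 3.0 h) | all else is in the flask from the start; the feed brings no volume worth counting | 15 h |
| east | 20 mM | 20.0 mM (in portions, 3, over 12 h) | first portion at the start, last at 12 h | 15 h |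
| north-west | 20 mM (fed, over 12 h) | 20.0 mM | all else is in the flask from the start; the feed brings no volume worth counting | 15 h |
| north | 20 mM | 20.0 mM (fed, over 12 h) | all else is in the flask from the start; the feed brings no volume worth counting | 15 h |
| south | 20 mM | 20.0 mM | everything together at the start | 15 h |

- violet (time / h: D / %, X / %, E / %): 2.00: 77.5, 4.9, 3.6; 4.00: 82.2, 4.6, 2.5; 5.00: 83.7, 4.2, 2.1; 8.00: 85.1, 2.3, 3.3; 10.0: 83.8, 4.8, 0.4
- ochre (time / h: D / %, X / %, E / %): 2.00: 42.4, 2.3, 39.7; 4.00: 43.2, 2.5, 36.8; 5.00: 45.1, 0.6, 34.2; 8.00: 45.6, 1.8, 29.7; 10.0: 44.0, 2.6, 27.5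
- blue (time / h: D / %, X / %, E / %): 2.00: 88.7, 4.4, 0; 4.00: 87.9, 5.2, 1.0; 5.00: 88.1, 5.2, 0.3; 8.00: 86.2, 6.0, 0; 10.0: 88.4, 4.1, 1.1

(each reading ± 1 percentage point)



- which flask leads in amount of D, in percent of the E charged ("all alike" within 1.5 percentage points) (south-east / east / north-west / north / south / all alike)
- how much D is there at the end, in percent of the E charged: south-east
- how much D is there at the end, in percent of the E charged: east
- how much D is there at the end, in percent of the E charged: north-west
- how much D is there at the end, in percent of the E charged: north
- how much D is there at the end, in percent of the E charged: south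

I build north one process at a time, with e as the fraction of the E charge still free and z as the fraction of the Z charge fed. Z is taken quickly: violet's E is down to 3.6 % by 2.00 h, well inside the feed time of 12 h.

With the main step alone, each Z takes one E and gives D, so my figure for north is 100 %.

Next comes the side share. Ochre's level D, divided by its Z fraction, gives D per Z:

s = 88.1 %

My figure for north drops to that value.

Last comes the waiting loss. Ochre's E keeps falling after D stops. I do not try to read the order from these scattered readings. I choose E meeting E, a loss of κe². Then 1/e climbs evenly: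

κ = 0.140 h⁻¹

Dividing this loss by the feed rate removes time:

de/dz = −(1 + We²)

W = κ × feed time = 1.68

W is the waiting number, the loss rate at full charge divided by the feed rate. In this reckoning, e reaches zero at the Z fraction below, taken by Simpson's rule:

z_stop = [1 + 4/(1 + W/4) + 1/(1 + W)]/6 = 69.9 %

D = s × z_stop = 61.6 %

The forecast differs. It reads ochre as “leftover E decays slowly” and gives north 71 %, between 63 % and 78 %. My figure lies below that range. For the others it gives south-east 81 %, east 72 %, north-west 87 % and south 84.5 %, with north-west leading.

The flasks give south-east 74.5 %, east 65.6 %, north-west 90.1 %, north 61.4 % and south 84.4 %, so north-west leads.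

    E + Z → L (k = 4.27 M⁻¹ min⁻¹)
    L → X (k = 0.00649 min⁻¹)
    E + L → G (k = 0.897 M⁻¹ min⁻¹)
    2 E → J (k = 0.0507 M⁻¹ min⁻¹)
    L → D (k = 0.120 min⁻¹)

With W at 1.68, north loses 30.1 % by my reckoning, and J holds 28.2 % of the E at 15.0 h. Taking away the step of 2 E into J cuts the gap between north-west and north from 29 percentage points to 8.2 points, the larger effect of the two steps removed. In south-east, W falls to 0.419, z_stop rises to 88.8 %, the reckoned loss is 11.2 %, and J holds 12.2 %.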